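The numbers in the tables were computed on assumed constants, noise included.

| flask | electrophile | nucleophile | scavenger | remark | time |
|---|---|---|---|---|---|
| Tuesday's | 0.080 M | 0.24 M | 0.040 M | the very flask that is asked about, followed so far |  |
| Sunday's | 0.054 M | 0.24 M | 0.040 M | run made earlier |  |
| flask | 0.080 M | 0.240 M | 0.0400 M |  | 2.0 d |

| run | time / h | electrophile / % | target / % |
|---|---|---|---|
| Tuesday's | 0.833 | 77.6 | 21.5 |
| Tuesday's | 1.33 | 67.4 | 32.9 |
| Tuesday's | 2.00 | 57.6 | 44.6 |
| Tuesday's | 2.50 | 52.6 | 48.1 |
| Tuesday's | 4.00 | 38.1 | 61.1 |
| Tuesday's | 6.00 | 29.2 | 71.0 |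
| Tuesday's | 10.0 | 22.1 | 75.6 |
| Sunday's | 4.00 | 34.4 | 64.8 |
| Sunday's | 6.00 | 26.2 | 75.4 |
| Sunday's | 8.00 | 18.3 | 79.0 |
| Sunday's | 15.0 | 11.7 | 88.7 |
| Sunday's | 20.0 | 13.9 | 87.8 |
| Sunday's | 30.0 | 12.7 | 89.2 |
| Sunday's | 50.0 | 16.9 | 83.7 |

(readings scatter by 1 percentage point)
- part of the electrophile that has reacted at 2.0 d
- share of free nucleophile in free nucleophile and protonated nucleophile together, at 2.0 d
- the earlier runs do not show how much of nucleophile is bound; that part of a forecast is a guess

- Count in fractions of the charge, not in molar, and the quick number you asked for comes from Tuesday's run, which is the asked flask itself: its first reading gives the electrophile a pseudo-first-order time constant of 3.28 h, and 2.0 d is 14.6 of those, so I expect the flask to stand at a stall, not in mid-curve.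
- Tuesday's last reading gives 2.59 for the stall number, the target fraction squared over the electrophile fraction left.
- If each target comes with one protonated nucleophile, the scavenger left out of the count, and you replace the falling nucleophile curve by its mean, a fixed fraction of its charge, this number goes with nucleophile charge squared over electrophile charge.
- Setting c squared over one minus c equal to it gives my 77.0%, but the scaling is loose: Sunday's reading at 15.0 h has 6.72 where it expects 3.83, and that reading was taken later than Tuesday's.
- Your forecast says 76% (68% to 83%) and 88% free (81% to 94%), “assuming one nucleophile is bound per target”; I give no number for the free share, since the readings do not show bound nucleophile.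
- The flask gives 77.0% reacted, with its target down from 80.2% at 1.00 d, so it is drifting back and not at a true stall; its stall number at that moment is 2.58, and it has 53.4% free, which is 35 percentage points less than your forecast.

    acid set free + scavenger → scavenged by-product (k = 1.10 /M/h)
    nucleophile + acid set free ⇌ idle adduct, settled at all times (K = 4.60 /M)
    2 nucleophile → self-condensation product (k = 0.150 /M/h)
    electrophile + nucleophile ⇌ acid set free + target (K = 0.430, k = 1.50 /M/h)
    nucleophile + acid set free ⇌ protonated nucleophile, settled at all times (K = 130 /M)

- For the neighbouring flask with 0.41 M of nucleophile, the same scaling lifts the stall number to 7.55, which reckons 89.4% reacted, and that neighbour gives 84.0%, which is less. At 2.0 d that neighbour holds 16% of its charged nucleophile unbound, and the asked flask holds 20%.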